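**Retrosynthetic overview**

- The target, 3,4,7-tribromo-2-chloro-1H-indole (14, achiral), rests on the C2(Cl)=C3(Br) bond of the pyrrole ring next to N1. C2 and its chlorine are read as one carbon of a 1-chloroalkyne, the C3 bromine as an incoming Br+, and N1–C2 as the ring-closing bond.
- 14 ⇐ N-tosylindole 13 by N–S cleavage (last step).
- 13 ⇐ sulfonanilide 12 + NBS: one bromocyclisation forms N1–C2 and C3–Br and closes the pyrrole ring. This is the only ring made; the benzene ring with C4–Br and C7–Br comes from the starting arene.
- 12 ⇐ terminal alkyne 10 (acetylide chlorination) ⇐ aniline 8 + TsCl 9 ⇐ aminoaldehyde 5 + Ohira–Bestmann reagent 6 ⇐ fluoroaldehyde 4 (SNAr with NH3) ⇐ 1,4-dibromo-2-fluorobenzene 1 (ortho-lithiation/formylation).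

Key step: step 6

**Route**

Step 1
Reactants: 1 1,4-dibromo-2-fluorobenzene
Product: 4 3,6-dibromo-2-fluorobenzaldehyde, via aryllithium 2 (not isolated), via lithium hemiaminolate 3 (not isolated)
Conditions: LiN(iPr)2 (LDA, 1.1 equiv), THF, −78 °C; DMF, −78 °C; cold dilute aq. HCl quench
Reagents that add atoms: N,N-dimethylformamide, CN(C)C=O
Why: Directed ortho-metalation followed by formylation with DMF: the C–H flanked by F and Br is the most acidic site, the amide base at −78 °C deprotonates it without bromine–lithium exchange, and the tetrahedral adduct of the aryllithium with DMF collapses to the aldehyde on acidic quench.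

Step 2
Reactants: 4 3,6-dibromo-2-fluorobenzaldehyde
Product: 5 2-amino-3,6-dibromobenzaldehyde
Conditions: 28% aq. NH3 (excess), DMSO, 80 °C, sealed tube
Reagents that add atoms: ammonia, N
Why: Nucleophilic aromatic substitution (SNAr): the fluorine is ortho to the formyl group and to a bromine, and fluoride leaves the Meisenheimer adduct far faster than bromide, so ammonia should replace only the fluorine.

Step 3
Reactants: 5 2-amino-3,6-dibromobenzaldehyde; 6 dimethyl (1-diazo-2-oxopropyl)phosphonate
Product: 8 3,6-dibromo-2-ethynylaniline, via diazoalkene 7 (not isolated)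
Conditions: K2CO3, MeOH, 0 °C→rt
Reagents that add atoms: none
Why: Ohira–Bestmann (Seyferth–Gilbert) homologation: methanolysis of 6 releases the diazomethylphosphonate anion, which adds to the aldehyde, eliminates dimethyl phosphate to give the diazoalkene, and loses N2 with a 1,2-hydrogen shift to the terminal alkyne under conditions that leave the aniline and the aryl bromides untouched.

Step 4
Reactants: 8 3,6-dibromo-2-ethynylaniline; 9 p-toluenesulfonyl chloride
Product: 10 N-(3,6-dibromo-2-ethynylphenyl)-4-methylbenzenesulfonamide
Conditions: pyridine, DMAP (cat.), CH2Cl2, 0→40 °C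
Reagents that add atoms: none
Why: N-Sulfonylation of an aniline with a sulfonyl chloride under pyridine/DMAP nucleophilic catalysis; the two ortho substituents slow the reaction but also disfavour a second sulfonylation.

Step 5
Reactants: 10 N-(3,6-dibromo-2-ethynylphenyl)-4-methylbenzenesulfonamide
Product: 12 N-[3,6-dibromo-2-(chloroethynyl)phenyl]-4-methylbenzenesulfonamide, via dilithio salt 11 (not isolated)
Conditions: LiN(SiMe3)2 (LiHMDS, 2.2 equiv), THF, −78 °C; NCS (1.05 equiv), −78→−40 °C; cold 1 M HCl quench
Reagents that add atoms: N-chlorosuccinimide, ClN1C(=O)CCC1=O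
Why: Electrophilic chlorination of a lithium acetylide (the standard route to 1-chloroalkynes): the first equivalent of base removes the sulfonamide N–H, the second the acetylenic C–H, NCS chlorinates the more nucleophilic carbon centre, and the silylamide base does not exchange with the aryl bromides.

Step 6
Reactants: 12 N-[3,6-dibromo-2-(chloroethynyl)phenyl]-4-methylbenzenesulfonamide
Product: 13 3,4,7-tribromo-2-chloro-1-(4-methylbenzenesulfonyl)indole
Conditions: NBS (1.1 equiv), MeCN, 0 °C→rt, dark
Reagents that add atoms: N-bromosuccinimide, BrN1C(=O)CCC1=O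
Why: Proposed new method: NBS should transfer Br+ to the chloroalkyne to give a bridged bromonium ion (or β-bromovinyl cation) whose positive charge sits mainly on the chlorine-bearing carbon, where a chlorine lone pair can share it; the sulfonamide nitrogen then attacks that carbon anti to bromine and gives up its proton to succinimide anion. The closest known reaction type is the 5-endo-dig halocyclisation of N-sulfonyl 2-alkynylanilines with NBS, NIS or I2 to 3-haloindoles, extended here to an alkyne that ends in chlorine. The pyrrole ring is closed by 5-endo-dig formation of N1–C2, the only mode available because attack at the inner alkyne carbon would require a four-membered ring. No stereocentre is formed. The step needs reaction at the alkyne in preference to the arene and a fixed sense of addition: two bromines and the N-sulfonyl group deactivate the benzene ring (its open position para to nitrogen becomes C5), and the ortho tether dictates that nitrogen bonds to the outer carbon and bromine to the inner one. C2–Cl and C3–Br are thus set together, and no N-unprotected 2-chloroindole with a free C3 position is ever handled.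

Step 7
Reactants: 13 3,4,7-tribromo-2-chloro-1-(4-methylbenzenesulfonyl)indole
Product: 14 3,4,7-tribromo-2-chloro-1H-indole
Conditions: TBAF (1 M in THF, 2 equiv), THF, rt→50 °C; dilute aq. HCl work-up
Reagents that add atoms: none
Why: Fluoride-mediated desulfonylation of an N-sulfonylindole: attack at sulfur expels the tetrahaloindolide, a good leaving group because of its four halogens, and relief of strain between the sulfonyl group and the flanking C7–Br and C2–Cl should make the cleavage easy.

**Compound list**

1 | 1,4-dibromo-2-fluorobenzene | Fc1cc(Br)ccc1Br | starting material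
2 | (3,6-dibromo-2-fluorophenyl)lithium | [Li]c1c(F)c(Br)ccc1Br | intermediate
3 | lithium (3,6-dibromo-2-fluorophenyl)(dimethylamino)methanolate | CN(C)C([O-])c1c(F)c(Br)ccc1Br.[Li+] | intermediate
4 | 3,6-dibromo-2-fluorobenzaldehyde | O=Cc1c(F)c(Br)ccc1Br | intermediate
5 | 2-amino-3,6-dibromobenzaldehyde | O=Cc1c(N)c(Br)ccc1Br | intermediate
6 | dimethyl (1-diazo-2-oxopropyl)phosphonate | COP(=O)(OC)C(=[N+]=[N-])C(C)=O | starting material
7 | 3,6-dibromo-2-(2-diazoethenyl)aniline | Nc1c(Br)ccc(Br)c1C=C=[N+]=[N-] | intermediate
8 | 3,6-dibromo-2-ethynylaniline | Nc1c(Br)ccc(Br)c1C#C | intermediate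
9 | p-toluenesulfonyl chloride | Cc1ccc(cc1)S(Cl)(=O)=O | starting material
10 | N-(3,6-dibromo-2-ethynylphenyl)-4-methylbenzenesulfonamide | Cc1ccc(cc1)S(=O)(=O)Nc1c(Br)ccc(Br)c1C#C | intermediate
11 | dilithium salt of 10 (N-lithio sulfonamide, lithium acetylide) | [Li+].[Li+].Cc1ccc(cc1)S(=O)(=O)[N-]c1c(Br)ccc(Br)c1C#[C-] | intermediate
12 | N-[3,6-dibromo-2-(chloroethynyl)phenyl]-4-methylbenzenesulfonamide | Cc1ccc(cc1)S(=O)(=O)Nc1c(Br)ccc(Br)c1C#CCl | intermediate
13 | 3,4,7-tribromo-2-chloro-1-(4-methylbenzenesulfonyl)indole | Cc1ccc(cc1)S(=O)(=O)n1c(Cl)c(Br)c2c(Br)ccc(Br)c12 | intermediate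
14 | 3,4,7-tribromo-2-chloro-1H-indole | Clc1[nH]c2c(Br)ccc(Br)c2c1Br | target

**Step count**

Total steps: 7. Longest linear sequence: 7.

**Steps most likely to fail**

1. Step 6. Bromination of the arene para to nitrogen, or plain addition of bromine and adventitious nucleophiles across the electron-poor chloroalkyne, may outrun the slow 5-endo attack of the hindered sulfonamide nitrogen. Fallback by known chemistry, setting out from 10 and coming back at 13: Cu(OAc)2 (catalytic, divalent copper) in 1,2-dichloroethane at reflux should cycloisomerise 10 by 5-endo-dig hydroamination to 4,7-dibromo-1-tosylindole F1. LiN(iPr)2 in THF at −78 °C should then lithiate C2, and hexachloroethane should deliver 4,7-dibromo-2-chloro-1-tosylindole F2. Br2 in CH2Cl2/AcOH with NaOAc should brominate C3 to give 13.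

2. Step 2. Condensation of ammonia at the formyl group followed by oligomerisation, or sluggish fluoride displacement at a position flanked by two substituents, may erode the amination. Fallback setting out from 4 and coming back at 5: NaN3 in DMSO at 50 °C should displace fluoride to give 2-azido-3,6-dibromobenzaldehyde F3. Staudinger reduction (PPh3, THF, then H2O) should convert the azide into the amine and give 5.

3. Step 5. Chlorine transfer to the sulfonamide nitrogen or to the amide base instead of the acetylide carbon, and oxidative coupling of the acetylide, may compete with C-chlorination. Fallback that brings in chlorine without an electrophilic chlorine source, setting out from 5 and coming back at 12: TsCl in pyridine should give N-(3,6-dibromo-2-formylphenyl)-4-methylbenzenesulfonamide F4. PPh3/BrCCl3 in MeCN should convert the formyl group into the 1,1-dichloroalkene N-[3,6-dibromo-2-(2,2-dichloroethenyl)phenyl]-4-methylbenzenesulfonamide F5. LiN(SiMe3)2 (2.2 equiv) in THF at −78 °C should then eliminate HCl to give 12.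

**Further compounds**

F1 | step 6 | 4,7-dibromo-1-tosylindole | Cc1ccc(cc1)S(=O)(=O)n1ccc2c(Br)ccc(Br)c12
F2 | step 6 | 4,7-dibromo-2-chloro-1-tosylindole | Cc1ccc(cc1)S(=O)(=O)n1c(Cl)cc2c(Br)ccc(Br)c12
F3 | step 2 | 2-azido-3,6-dibromobenzaldehyde | O=Cc1c(N=[N+]=[N-])c(Br)ccc1Br
F4 | step 5 | N-(3,6-dibromo-2-formylphenyl)-4-methylbenzenesulfonamide | Cc1ccc(cc1)S(=O)(=O)Nc1c(Br)ccc(Br)c1C=O
F5 | step 5 | N-[3,6-dibromo-2-(2,2-dichloroethenyl)phenyl]-4-methylbenzenesulfonamide | Cc1ccc(cc1)S(=O)(=O)Nc1c(Br)ccc(Br)c1C=C(Cl)Cl
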